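Amounts are what you are asked for, so start there: two flasks with the same charge and temperature, read at different times.

| flask | starting material | temperature | remark | time |
|---|---|---|---|---|
| birch | 0.067 M | 20 °C | run made earlier |  |
| oak | 0.15 M | 35 °C | run made earlier |  |
| north | 0.10 M | 35 °C |  | 25 min |
| north-east | 0.10 M | 35 °C |  | 15 min |

- birch (time / min: target / %, starting material / %): 4.00: 0, 2.5; 6.00: 1.4, 0; 10.0: 8.7, 0.6; 15.0: 19.9, 2.1; 20.0: 32.0, 0; 30.0: 57.2, 0; 50.0: 81.2, 0.2
- oak (time / min: target / %, starting material / %): 2.00: 9.0, 0; 3.00: 19.6, 0.7; 5.00: 43.2, 1.1; 8.00: 71.8, 2.1; 10.0: 79.4, 0; 15.0: 93.2, 0; 25.0: 97.5, 0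

(scatter of a reading: 1 percentage point)



1. which one finishes higher in amount of target, in percent of the starting material charged ("neither" within 2 percentage points) (north / north-east / neither)
2. amount of target at the end, in percent of the starting material charged, north
3. amount of target at the end, in percent of the starting material charged, north-east

The oak run stands at the temperature of both flasks. Its starting material reads at most 2.1%, yet target keeps arriving, so follow the rate of that arrival. Target gains 24 percentage points from 3.00 min to 5.00 min, 14 points from 10.0 min to 15.0 min, and 4.3 points from there to 25.0 min.

What slows it? Take the last reading, 97.5%, as the level target is heading for, and watch the shortfall below it. From 8.00 min to 15.0 min the shortfall shrinks at 0.255 min⁻¹, and if I take the rate to fall by the same factor in equal times, 2.71 min is the halving time of the rate. A second-order rate would fade ever more weakly as the shortfall shrinks. Here the earlier stretch alone gives 0.175 min⁻¹, lower than the whole, so I take first order in the amount still on its way. This is a reading with scatter, and birch and oak change charge and temperature together.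

First order means the charge leaves the percent curve alone, so my reckoning puts north-east at oak's 93.2%. The 10.0 min more that north gets are 3.68 halvings, which cut the rate to 7.78% of its value, so north reaches about 97.5%, and north finishes higher.

The forecast says north, with 96% and 87%, taking “values between these two cases”, whereas I stay on the first-order curve.

The flask gives north: north 97.9%, north-east 93.9%.

    starting material → intermediate A (k = 5.20 min⁻¹, Ea = 88.0 kJ mol⁻¹)
    intermediate A → intermediate B (k = 0.638 min⁻¹, Ea = 83.0 kJ mol⁻¹)
    intermediate B → intermediate C (k = 0.267 min⁻¹, Ea = 79.0 kJ mol⁻¹)
    intermediate C → target (k = 1.04 min⁻¹, Ea = 74.0 kJ mol⁻¹)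
    2 starting material → self-condensation product (k = 0.953 L mol⁻¹ min⁻¹, Ea = 64.0 kJ mol⁻¹)
    (constants at 35 °C)

The gap between them comes from the difference in time: north-east reads 93.9% as it stands and 97.9% without that difference. North-east at 15 min stands 4.3 points below its level at 150 min. With the halving time 2.71 min, that shortfall shrinks over north's extra 10.0 min to 0.34 points, and north in fact gains 0.3 points by 250 min.

The numbers in the tables were generated by integration for substances that don't exist.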